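**Retrosynthetic overview**

1. Numbering: ring A is C1 (carrying the exocyclic methylene C11), C2, C3, C4 (isopropyl), C5, C6 (enoate oxygen); ring B is C2, C3, C7 (side-chain carbinol C10), C8 (ketone), C9 (2-methylbutanoate oxygen); β is the face of H2. The strategy rests on cyclopentanone ring B, fused to ring A at C2–C3 with its carbonyl C8 opposite the fusion and the methylene on the neighbouring ring-A carbon C1. This pattern is the imprint of an alkyne (C3≡C7), carbon monoxide (C8) and a vinyl group (C2=C9) held on C1.
2. Late stage: the C6 ester by acylation, the C9 ester by Mitsunobu inversion of a C9 alcohol from enolate hydroxylation, and C7–C10 by fluoride-catalysed aldol addition of the C7 silyl enol ether. That enol ether comes from trapping the regiodefined enolate left by dissolving-metal reduction of the enone, which also sets the trans ring fusion.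
3. Key disconnection: C2–C3, C7–C8 and C8–C9 by an intramolecular Pauson–Khand reaction, which closes rings A and B in the same step. C11 is carried through it as a CH2SiMe3 group on a C1 carbinol and released afterwards by Peterson elimination.
4. The enyne comes from (R)-cryptone (3-methylbutanal plus butenone) by ozonolysis, alkynylation, auxiliary-controlled C6 hydroxylation, Weinreb amide formation, and vinyl then Me3SiCH2 addition.

Key step: step 11

Remark 1: a conjugated C1=C11/C2=C9 diene would offer the alkyne its 1,1-disubstituted C1=C11 bond in a five-ring (1,6-enyne) closure that is expected to outrun the six-ring closure wanted here. The methylene is therefore stored as CH2SiMe3/OH on C1, so the vinyl group is the only alkene in the key step; the C1 configuration is uncontrolled and is erased in step 12.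

Remark 2: the sense of induction in step 1 is taken from the usual shielding model for diarylprolinol ether enamines; the (R)-catalyst is expected to give the (R)-aldehyde, and the enantiomeric catalyst would be used if the opposite sense were found.

**Route**

Step 1
Reactants: 1 3-methylbutanal; 2 but-3-en-2-one
Product: 3 (2R)-5-oxo-2-(propan-2-yl)hexanal
Conditions: (R)-2-[methoxy(diphenyl)methyl]pyrrolidine (5 mol %), ethyl 3,4-dihydroxybenzoate (20 mol %), neat, 4 °C
Reagents that add atoms: none
Why: Enamine-catalysed Michael addition in which the (E)-enamine of 1 adds to the enone on the face away from the diarylmethyl arm of the catalyst, which sets the isopropyl-bearing centre (the later C4) as (R).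

Step 2
Reactants: 3 (2R)-5-oxo-2-(propan-2-yl)hexanal
Product: 4 (R)-cryptone, (4R)-4-(propan-2-yl)cyclohex-2-en-1-one
Conditions: LiOH (cat.), iPrOH, rt
Reagents that add atoms: none
Why: Intramolecular aldol condensation (second half of a Robinson-type annulation) in which the methyl ketone enolate closes onto the aldehyde and dehydration gives the enone, the mild base being expected to leave the C4 centre intact.

Step 3
Reactants: 4 (R)-cryptone
Product: 5 (4R)-4-formyl-5-methylhexanoic acid
Conditions: O3, acetone/H2O (19:1), 0 °C; N2 purge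
Reagents that add atoms: ozone, O=[O+][O-]; water, O
Why: Ozonolysis of a conjugated enone in a participating solvent takes the abnormal course in which the first-formed α-keto aldehyde is cleaved by the peroxide generated alongside, so that the enone α-carbon leaves as formic acid, the ring carbonyl becomes the acid and the aldehyde next to the stereocentre is kept.

Step 4
Reactants: 5 (4R)-4-formyl-5-methylhexanoic acid; 6 dimethyl (1-diazo-2-oxopropyl)phosphonate
Product: 7 (4R)-4-(propan-2-yl)hex-5-ynoic acid
Conditions: K2CO3, MeOH, 0 °C → rt; acidic work-up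
Reagents that add atoms: none
Why: Ohira–Bestmann (Seyferth–Gilbert) homologation in which methanolysis of 6 gives the diazomethylphosphonate anion, which adds to the aldehyde and loses phosphate and N2 to give the terminal alkyne under conditions mild enough to spare the α-stereocentre.

Step 5
Reactants: 7 (4R)-4-(propan-2-yl)hex-5-ynoic acid; 8 (4S)-4-benzyl-1,3-oxazolidin-2-one
Product: 10 (4S)-4-benzyl-3-[(4R)-4-(propan-2-yl)hex-5-ynoyl]-1,3-oxazolidin-2-one, via mixed pivalic anhydride 9 (not isolated)
Conditions: t-BuCOCl, Et3N, THF, −20 °C; then 8, LiCl, rt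
Reagents that add atoms: none
Why: N-Acylation of the oxazolidinone through the mixed anhydride under LiCl/amine activation needs no strong base, so the alkyne C–H is left alone.

Step 6
Reactants: 10 (4S)-4-benzyl-3-[(4R)-4-(propan-2-yl)hex-5-ynoyl]-1,3-oxazolidin-2-one
Product: 12 (4S)-4-benzyl-3-[(2S,4R)-2-hydroxy-4-(propan-2-yl)hex-5-ynoyl]-1,3-oxazolidin-2-one, via sodium enolate 11 (not isolated)
Conditions: NaN(SiMe3)2, THF, −78 °C; 3-phenyl-2-(phenylsulfonyl)oxaziridine, −78 °C; aq. NH4Cl
Reagents that add atoms: 3-phenyl-2-(phenylsulfonyl)oxaziridine, O=S(=O)(c1ccccc1)N1OC1c1ccccc1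
Why: Auxiliary-controlled enolate oxidation (Davis oxaziridine) in which the chelated sodium (Z)-enolate is attacked on the face opposite the benzyl group, which sets the carbinol centre (the later C6) as (S).

Step 7
Reactants: 12 (4S)-4-benzyl-3-[(2S,4R)-2-hydroxy-4-(propan-2-yl)hex-5-ynoyl]-1,3-oxazolidin-2-one
Product: 13 (2S,4R)-2-hydroxy-N-methoxy-N-methyl-4-(propan-2-yl)hex-5-ynamide
Conditions: MeONHMe·HCl, AlMe3, CH2Cl2, 0 °C → rt
Reagents that add atoms: N,O-dimethylhydroxylamine hydrochloride, CNOC.Cl
Why: Aluminium amide transamination to the Weinreb amide, in which the aluminium alkoxide of the free α-hydroxyl directs attack to the exocyclic carbonyl and releases the auxiliary.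

Step 8
Reactants: 13 (2S,4R)-2-hydroxy-N-methoxy-N-methyl-4-(propan-2-yl)hex-5-ynamide
Product: 14 (2S,4R)-N-methoxy-N-methyl-4-(propan-2-yl)-2-(triethylsilyloxy)hex-5-ynamide
Conditions: Et3SiCl, imidazole, CH2Cl2, 0 °C
Reagents that add atoms: chlorotriethylsilane, CC[Si](Cl)(CC)CC
Why: Standard silylation of a secondary alcohol gives a C6 ether that survives organometallic, cobalt and dissolving-metal steps and can later be removed in the presence of a tert-butyldimethylsilyl ether.

Step 9
Reactants: 14 (2S,4R)-N-methoxy-N-methyl-4-(propan-2-yl)-2-(triethylsilyloxy)hex-5-ynamide; 15 vinylmagnesium bromide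
Product: 16 (4S,6R)-6-(propan-2-yl)-4-(triethylsilyloxy)oct-1-en-7-yn-3-one
Conditions: CH2=CHMgBr (3 equiv), THF, −78 → 0 °C; inverse quench into cold aq. HCl
Reagents that add atoms: none
Why: Weinreb ketone synthesis in which the chelated tetrahedral intermediate prevents over-addition, the acidic inverse quench keeps the liberated amine from adding to the enone, and the alkynyl C–H that consumes one equivalent of reagent is restored on quench.

Step 10
Reactants: 16 (4S,6R)-6-(propan-2-yl)-4-(triethylsilyloxy)oct-1-en-7-yn-3-one; 17 (trimethylsilyl)methylmagnesium chloride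
Product: 18 (4S,6R)-6-(propan-2-yl)-4-(triethylsilyloxy)-3-[(trimethylsilyl)methyl]oct-1-en-7-yn-3-ol (both C3 epimers; chain C3 is C1 of the target numbering)
Conditions: Me3SiCH2MgCl, CeCl3, THF, −78 °C; aq. NH4Cl
Reagents that add atoms: none
Why: 1,2-Addition of the weakly basic organocerium reagent to the enone carbonyl (first half of a Peterson olefination) gives the tertiary β-hydroxysilane without enolising the C6 centre, and the new carbinol centre needs no control because it becomes trigonal in step 12.

Step 11
Reactants: 18 (4S,6R)-6-(propan-2-yl)-4-(triethylsilyloxy)-3-[(trimethylsilyl)methyl]oct-1-en-7-yn-3-ol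
Product: 20 4-hydroxy-7-(propan-2-yl)-5-(triethylsilyloxy)-4-[(trimethylsilyl)methyl]-3,3a,4,5,6,7-hexahydro-2H-inden-2-one (H2 cis to H4; C6 oxygen trans to the isopropyl group; both C1 epimers), via hexacarbonyldicobalt alkyne complex 19 (not isolated)
Conditions: Co2(CO)8, CH2Cl2, rt; then N-methylmorpholine N-oxide, 0 °C → rt
Reagents that add atoms: dicobalt octacarbonyl, O=C=[Co](=C=O)(=C=O)(=C=O)[Co](=C=O)(=C=O)(=C=O)=C=O
Why: The terminal alkyne forms its Co2(CO)6 complex, the N-oxide removes a CO ligand to open a site for the vinyl group, which inserts into the Co–C3 bond to make C2–C3, and CO insertion followed by reductive elimination makes C7–C8 and C8–C9. The closest known reaction type is the N-oxide-promoted intramolecular Pauson–Khand reaction of 1,7-enynes to bicyclo[4.3.0]non-1(9)-en-8-ones. Ring A closes in a six-exo mode as the four-atom tether C4–C5–C6–C1 is drawn into the metallacycle, and ring B (C2, C3, C7, C8, C9) is the five-membered ring created by the [2+2+1] union itself. The only new stereocentre, C2, is set by chair-like folding of the tether, in which the C4 isopropyl group is equatorial, the trans-disposed C6 silyloxy group is then axial, and C9 must lie equatorial on C2 to reach the cobalt-bound C7, so that H2 becomes axial and cis to H4. The step needs that facial selectivity and the use of a single alkene; the second is secured by the substrate, because C11 is present as CH2SiMe3 on a carbinol carbon and not as a C1=C11 double bond, so a five-ring closure onto the alkyne cannot compete. The fully substituted C1 and the branched C4 also favour the folded rotamer needed for six-ring closure, and both C1 epimers can use the same chair.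

Step 12
Reactants: 20 4-hydroxy-7-(propan-2-yl)-5-(triethylsilyloxy)-4-[(trimethylsilyl)methyl]-3,3a,4,5,6,7-hexahydro-2H-inden-2-one
Product: 21 4-methylidene-7-(propan-2-yl)-5-(triethylsilyloxy)-3,3a,4,5,6,7-hexahydro-2H-inden-2-one (H2 cis to H4; C6 oxygen trans to the isopropyl group)
Conditions: camphorsulfonic acid (5 mol %), CH2Cl2, 0 °C; Et3N quench
Reagents that add atoms: none
Why: Acid-promoted Peterson elimination in which ionisation of the tertiary carbinol is assisted by the β-silicon and loss of the silyl group can only place the double bond between C1 and C11, so the exocyclic methylene forms regiospecifically from either C1 epimer.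

Step 13
Reactants: 21 4-methylidene-7-(propan-2-yl)-5-(triethylsilyloxy)-3,3a,4,5,6,7-hexahydro-2H-inden-2-one
Product: 23 trans-fused trimethylsilyl enol ether (C7=C8–OSiMe3; H2 β; H3 α; isopropyl α; C6 OSiEt3 β; C1 methylidene), via lithium enolate 22 (not isolated)
Conditions: Li, NH3(l)/THF, −78 °C; isoprene; NH3 off; Me3SiCl, Et3N, THF, −78 → 0 °C
Reagents that add atoms: chlorotrimethylsilane, C[Si](C)(C)Cl
Why: Dissolving-metal (Birch-type) reduction of the enone in which the β-carbon C3 is protonated by ammonia on the axial lobe leading to the more stable trans-fused hydrindane (H3 anti to H2), and the lithium enolate, formed only towards C7, is trapped on oxygen as the silyl enol ether.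

Step 14
Reactants: 23 trans-fused trimethylsilyl enol ether; 24 acetaldehyde
Product: 26 trans-fused C8 ketone bearing 7α-[(1S)-1-hydroxyethyl] (H7 β; otherwise as 23), via C10 trimethylsilyl ether 25 (not isolated)
Conditions: (Me2N)3S+ Me3SiF2− (10 mol %), CH3CHO, THF, −78 °C; then citric acid, MeOH, 0 °C
Reagents that add atoms: none
Why: Fluoride-catalysed Mukaiyama aldol addition in which the silicate fluoride activates the Si–O bond of the regiodefined enol ether and the resulting metal-free enolate equivalent adds to the aldehyde through an open, extended transition state, known to favour the syn (erythro) adduct whatever the enolate geometry, which sets C10 as (S) relative to C7; the aldehyde should approach the α face of C7, anti to the C3–C4 bond, so the hydroxyethyl group ends trans to C4, and immediate silylation of the aldolate shuts off retro-aldol equilibration before mild acidic methanolysis frees the C10 hydroxyl.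

Step 15
Reactants: 26 trans-fused C8 ketone bearing 7α-[(1S)-1-hydroxyethyl]
Product: 27 C10 tert-butyldimethylsilyl ether of 26
Conditions: t-BuMe2SiOTf, 2,6-lutidine, CH2Cl2, −78 °C
Reagents that add atoms: tert-butyldimethylsilyl trifluoromethanesulfonate, CC(C)(C)[Si](C)(C)OS(=O)(=O)C(F)(F)F
Why: Silylation with a silyl triflate and a hindered base at low temperature protects the β-hydroxyl without retro-aldol cleavage and blocks the alkoxide-driven fragmentation that a later enolisation would invite.

Step 16
Reactants: 27 C10 tert-butyldimethylsilyl ether of 26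
Product: 29 9β-hydroxy ketone (H9 α; C9 epimeric to the target oxygenation), via potassium enolate 28 (not isolated)
Conditions: KN(SiMe3)2, THF, −78 °C; 3-phenyl-2-(phenylsulfonyl)oxaziridine, −78 °C; aq. NH4Cl
Reagents that add atoms: 3-phenyl-2-(phenylsulfonyl)oxaziridine, O=S(=O)(c1ccccc1)N1OC1c1ccccc1
Why: Kinetic deprotonation takes the C9 methylene and not the hindered C7 methine, and oxygen transfer from the oxaziridine (Davis oxidation) is expected on the β face of C9, anti to the C2–C1 bond, giving the 9β alcohol.

Step 17
Reactants: 29 9β-hydroxy ketone; 30 (2R)-2-methylbutanoic acid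
Product: 31 9α-[(2R)-2-methylbutanoyloxy] ketone (C6 OSiEt3; C10 OSi-t-BuMe2)
Conditions: PPh3, diisopropyl azodicarboxylate, toluene, 0 °C → rt
Reagents that add atoms: none
Why: Mitsunobu esterification in which SN2 displacement of the alkoxyphosphonium ion by the carboxylate, accelerated by the adjacent carbonyl, inverts C9 to the α-acyloxy configuration of the target and leaves the α-centre of the acid untouched.

Step 18
Reactants: 31 9α-[(2R)-2-methylbutanoyloxy] ketone
Product: 32 C6 β-alcohol (C9 ester and C10 silyl ether retained)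
Conditions: pyridinium p-toluenesulfonate (cat.), MeOH/CH2Cl2, 0 °C
Reagents that add atoms: none
Why: Acid-catalysed methanolysis removes the triethylsilyl ether much faster than the more hindered tert-butyldimethylsilyl ether and does not disturb the ester or the ketone.

Step 19
Reactants: 32 C6 β-alcohol; 33 (2E)-3-methylpent-2-enoic acid
Product: 35 C6 (E)-3-methylpent-2-enoate of 32 (C10 still silylated), via mixed trichlorobenzoic anhydride 34 (not isolated)
Conditions: 2,4,6-trichlorobenzoyl chloride, Et3N, THF, rt; then 32, DMAP, toluene, rt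
Reagents that add atoms: none
Why: Yamaguchi esterification in which DMAP opens the mixed anhydride at the enoyl carbonyl and the acylpyridinium ion acylates the hindered axial C6 alcohol with retention at C6.

Step 20
Reactants: 35 C6 (E)-3-methylpent-2-enoate of 32
Product: 36 CNP0224363.1
Conditions: HF·pyridine, pyridine/THF, 0 °C → rt
Reagents that add atoms: none
Why: Fluoride-mediated desilylation under mildly acidic, buffered conditions frees the C10 hydroxyl without retro-aldol cleavage or β-elimination of the β-hydroxy ketone and without touching either ester.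

**Compound list**

1 | 3-methylbutanal | CC(C)CC=O | starting material
2 | but-3-en-2-one | CC(=O)C=C | starting material
3 | (2R)-5-oxo-2-(propan-2-yl)hexanal | CC(=O)CC[C@H](C(C)C)C=O | intermediate
4 | (R)-cryptone, (4R)-4-(propan-2-yl)cyclohex-2-en-1-one | O=C1C=C[C@@H](C(C)C)CC1 | intermediate
5 | (4R)-4-formyl-5-methylhexanoic acid | OC(=O)CC[C@H](C(C)C)C=O | intermediate
6 | dimethyl (1-diazo-2-oxopropyl)phosphonate | COP(=O)(OC)C(=[N+]=[N-])C(C)=O | starting material
7 | (4R)-4-(propan-2-yl)hex-5-ynoic acid | OC(=O)CC[C@H](C(C)C)C#C | intermediate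
8 | (4S)-4-benzyl-1,3-oxazolidin-2-one | O=C1N[C@@H](Cc2ccccc2)CO1 | starting material
9 | mixed anhydride of 7 with pivalic acid | CC(C)(C)C(=O)OC(=O)CC[C@H](C(C)C)C#C | intermediate
10 | (4S)-4-benzyl-3-[(4R)-4-(propan-2-yl)hex-5-ynoyl]-1,3-oxazolidin-2-one | O=C1OC[C@H](Cc2ccccc2)N1C(=O)CC[C@H](C(C)C)C#C | intermediate
11 | sodium (Z)-enolate of 10 | O=C1OC[C@H](Cc2ccccc2)N1/C(O[Na])=C/C[C@H](C(C)C)C#C | intermediate
12 | (4S)-4-benzyl-3-[(2S,4R)-2-hydroxy-4-(propan-2-yl)hex-5-ynoyl]-1,3-oxazolidin-2-one | O=C1OC[C@H](Cc2ccccc2)N1C(=O)[C@@H](O)C[C@H](C(C)C)C#C | intermediate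
13 | (2S,4R)-2-hydroxy-N-methoxy-N-methyl-4-(propan-2-yl)hex-5-ynamide | CON(C)C(=O)[C@@H](O)C[C@H](C(C)C)C#C | intermediate
14 | (2S,4R)-N-methoxy-N-methyl-4-(propan-2-yl)-2-(triethylsilyloxy)hex-5-ynamide | CON(C)C(=O)[C@@H](O[Si](CC)(CC)CC)C[C@H](C(C)C)C#C | intermediate
15 | vinylmagnesium bromide | C=C[Mg]Br | starting material
16 | (4S,6R)-6-(propan-2-yl)-4-(triethylsilyloxy)oct-1-en-7-yn-3-one | C=CC(=O)[C@@H](O[Si](CC)(CC)CC)C[C@H](C(C)C)C#C | intermediate
17 | (trimethylsilyl)methylmagnesium chloride | C[Si](C)(C)C[Mg]Cl | starting material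
18 | (4S,6R)-6-(propan-2-yl)-4-(triethylsilyloxy)-3-[(trimethylsilyl)methyl]oct-1-en-7-yn-3-ol, both C3 epimers (Pauson–Khand precursor) | C[Si](C)(C)CC(O)(C=C)[C@@H](O[Si](CC)(CC)CC)C[C@H](C(C)C)C#C | intermediate
19 | hexacarbonyldicobalt complex of the alkyne of 18 | C[Si](C)(C)CC(O)(C=C)[C@@H](O[Si](CC)(CC)CC)C[C@H](C(C)C)C12C3[Co]1(=C=O)(=C=O)(=C=O)[Co]23(=C=O)(=C=O)=C=O | intermediate
20 | 4-hydroxy-7-(propan-2-yl)-5-(triethylsilyloxy)-4-[(trimethylsilyl)methyl]-3,3a,4,5,6,7-hexahydro-2H-inden-2-one, H2 cis to H4, both C1 epimers (Pauson–Khand product) | C[Si](C)(C)CC1(O)[C@H]2CC(=O)C=C2[C@@H](C(C)C)C[C@@H]1O[Si](CC)(CC)CC | intermediate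
21 | 4-methylidene-7-(propan-2-yl)-5-(triethylsilyloxy)-3,3a,4,5,6,7-hexahydro-2H-inden-2-one, H2 cis to H4, C6 oxygen trans to isopropyl | C=C1[C@H]2CC(=O)C=C2[C@@H](C(C)C)C[C@@H]1O[Si](CC)(CC)CC | intermediate
22 | lithium enolate (C7=C8–OLi) of the trans-fused ketone | C=C1[C@@H]2[C@H](C=C(O[Li])C2)[C@@H](C(C)C)C[C@@H]1O[Si](CC)(CC)CC | intermediate
23 | trans-fused trimethylsilyl enol ether (C7=C8–OSiMe3; H2 β, H3 α, isopropyl α, C6 OSiEt3 β) | C=C1[C@@H]2[C@H](C=C(O[Si](C)(C)C)C2)[C@@H](C(C)C)C[C@@H]1O[Si](CC)(CC)CC | intermediate
24 | acetaldehyde | CC=O | starting material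
25 | C10 trimethylsilyl ether of 26 | C=C1[C@@H]2[C@H]([C@H]([C@H](C)O[Si](C)(C)C)C(=O)C2)[C@@H](C(C)C)C[C@@H]1O[Si](CC)(CC)CC | intermediate
26 | trans-fused C8 ketone with 7α-[(1S)-1-hydroxyethyl], C6 OSiEt3 | C=C1[C@@H]2[C@H]([C@H]([C@H](C)O)C(=O)C2)[C@@H](C(C)C)C[C@@H]1O[Si](CC)(CC)CC | intermediate
27 | C10 tert-butyldimethylsilyl ether of 26 | C=C1[C@@H]2[C@H]([C@H]([C@H](C)O[Si](C)(C)C(C)(C)C)C(=O)C2)[C@@H](C(C)C)C[C@@H]1O[Si](CC)(CC)CC | intermediate
28 | potassium enolate (C8=C9) of 27 | C=C1[C@@H]2[C@H]([C@H]([C@H](C)O[Si](C)(C)C(C)(C)C)C(O[K])=C2)[C@@H](C(C)C)C[C@@H]1O[Si](CC)(CC)CC | intermediate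
29 | 9β-hydroxy ketone | C=C1[C@@H]2[C@H]([C@H]([C@H](C)O[Si](C)(C)C(C)(C)C)C(=O)[C@H]2O)[C@@H](C(C)C)C[C@@H]1O[Si](CC)(CC)CC | intermediate
30 | (2R)-2-methylbutanoic acid | CC[C@@H](C)C(=O)O | starting material
31 | 9α-[(2R)-2-methylbutanoyloxy] ketone, C6 OSiEt3, C10 OSi-t-BuMe2 | C=C1[C@@H]2[C@H]([C@H]([C@H](C)O[Si](C)(C)C(C)(C)C)C(=O)[C@@H]2OC(=O)[C@H](C)CC)[C@@H](C(C)C)C[C@@H]1O[Si](CC)(CC)CC | intermediate
32 | C6 β-alcohol | C=C1[C@@H]2[C@H]([C@H]([C@H](C)O[Si](C)(C)C(C)(C)C)C(=O)[C@@H]2OC(=O)[C@H](C)CC)[C@@H](C(C)C)C[C@@H]1O | intermediate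
33 | (2E)-3-methylpent-2-enoic acid | CC/C(C)=C/C(=O)O | starting material
34 | mixed anhydride of 33 with 2,4,6-trichlorobenzoic acid | CC/C(C)=C/C(=O)OC(=O)c1c(Cl)cc(Cl)cc1Cl | intermediate
35 | C6 (E)-3-methylpent-2-enoate, C10 OSi-t-BuMe2 | C=C1[C@@H]2[C@H]([C@H]([C@H](C)O[Si](C)(C)C(C)(C)C)C(=O)[C@@H]2OC(=O)[C@H](C)CC)[C@@H](C(C)C)C[C@@H]1OC(=O)/C=C(\C)CC | intermediate
36 | CNP0224363.1; in the numbering above 2S,3R,4R,6S,7R,9R,10S with a (2R)-2-methylbutanoate on C9 and an (E)-3-methylpent-2-enoate on C6 | C=C1[C@@H]2[C@H]([C@H]([C@H](C)O)C(=O)[C@@H]2OC(=O)[C@H](C)CC)[C@@H](C(C)C)C[C@@H]1OC(=O)/C=C(\C)CC | target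

**Step count**

Total steps: 20. Longest linear sequence: 20 steps (from 1 and 2 to 36).

**Steps most likely to fail**

1. Step 11 (Pauson–Khand). What may go wrong: the six-membered ring closes too slowly from the 1,7-enyne, so that decomplexation or alkyne oligomerisation takes over, or the two faces of the vinyl group are not discriminated well enough at C2. Fallback, setting out from 18 and returning at 20: the one-carbon unit is changed from carbon monoxide to an isocyanide on zerovalent nickel. Treatment of 18 with Ni(C8H12)2 (bis(cycloocta-1,5-diene)nickel), PBu3 and 2,6-dimethylphenyl isocyanide should give oxidative cyclisation of the alkyne and vinyl group to a nickelacyclopentene, isocyanide insertion and reductive elimination to the bicyclic N-(2,6-dimethylphenyl) imine F1. Buffered hydrolysis (aqueous NaOAc/AcOH) of the imine then gives 20.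

2. Step 14 (aldol). What may go wrong: poor simple diastereoselection at C10 (anti instead of syn), proton transfer from acetaldehyde to the fluoride-activated enolate so that the enol ether is merely desilylated, or addition to the β face of C7. Fallback, setting out from 21 and returning at 26: the silyl enol ether is left out and the open transition state is exchanged for a closed one on titanium. Enone 21 is reduced with Li in NH3/THF containing one equivalent of t-BuOH at −78 °C and the ammonia is removed. The lithium enolate 22 is then treated in THF at −78 °C with ClTi(OiPr)3 to give the triisopropoxytitanium enolate F2. This class of enolate is known to favour the syn aldol from cyclic ketones, so addition of 24 at −78 °C and quenching with aqueous NH4Cl should give 26.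

3. Step 17 (Mitsunobu). What may go wrong: displacement at the hindered C9 carbinol fails, the alkoxyphosphonium ion collapsing instead by elimination towards C2 or by acyl transfer with retention. Fallback, setting out from 27 and returning at 31: the oxygen is brought in as the nucleophile. The potassium enolate 28 generated from 27 is quenched with N-bromosuccinimide at −78 °C to give the 9β-bromo ketone F3 (bromine delivered to the face used by oxygen in step 16). Cesium (2R)-2-methylbutanoate (from 30 and Cs2CO3) in DMF then displaces bromide with inversion to give 31.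

**Further compounds**

F1 | step 11 | bicyclic N-(2,6-dimethylphenyl) imine of 20 (C8=N–aryl) | C[Si](C)(C)CC1(O)[C@H]2CC(=Nc3c(C)cccc3C)C=C2[C@@H](C(C)C)C[C@@H]1O[Si](CC)(CC)CC
F2 | step 14 | triisopropoxytitanium enolate (C7=C8–OTi) from 22 | C=C1[C@@H]2[C@H](C=C(O[Ti](OC(C)C)(OC(C)C)OC(C)C)C2)[C@@H](C(C)C)C[C@@H]1O[Si](CC)(CC)CC
F3 | step 17 | 9β-bromo ketone from 27 | C=C1[C@@H]2[C@H]([C@H]([C@H](C)O[Si](C)(C)C(C)(C)C)C(=O)[C@H]2Br)[C@@H](C(C)C)C[C@@H]1O[Si](CC)(CC)CC
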